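**Proposed synthesis of CNP0156611.2 (compound 24) by growing the C3 resorcinol ring through a Danheiser benzannulation**

## The problem

Compound 24 is a trans-2,3-diaryl-2,3-dihydrobenzofuran. Its benzo ring (ring A) carries a hydroxyl at C4 and an (E)-4-hydroxystyryl group at C6; C2 carries a 2,4-dihydroxyphenyl ring (ring B) and C3 a 3,5-dihydroxyphenyl ring (ring C). The only stereocentres are C2 and C3, adjacent, both S, with the aryl groups trans. Trans is the thermodynamically preferred arrangement, so one centre set absolutely can steer the other: C3 can be equilibrated against a fixed C2 while it carries a carbonyl group, and C2 would re-close trans to an intact C3 if its C–O bond ever ionised. The C2–O1 bond is the weak point of the skeleton, because it is a benzylic aryl ether whose aryl group has oxygen donors ortho and para and therefore ionises under acid. An acceptor on C3 also opens a β-elimination path for the O1 phenoxide. The electron-rich stilbene does not survive ketenes, strong electrophiles or prolonged acid, and the six phenols are best kept as ethers until the end. C3 is crowded by the C4 oxygen and the C2 aryl group, so attaching ring C as an intact arene with stereocontrol is unattractive. The enabling feature is ring C itself: its oxygens at positions 3 and 5 are both meta to the ring carbon bonded to C3, which is exactly the pattern formed when a 3-substituted cyclobutenone combines with an alkoxyacetylene. Ring C can therefore be grown from a two-carbon handle on C3 after both stereocentres are in place.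

## Retrosynthesis

**24 from 23.** The six O–alkyl bonds (five O–methyl, one O–ethyl) are cut last. Methyl is used on rings A and B because the C4 oxygen sits ortho to the carbene carbon in the ring-forming step and must not offer an activated C–H bond, and because methyl ethers survive organolithium, alkoxide, hydride, zinc and palladium chemistry. The ethyl group comes with the key step. The forward reaction is one exhaustive Lewis-acid dealkylation; this is the price of robust protection and is treated among the risks.

**23 from 21 and 22.** The C6–vinyl bond is cut. Keeping a bromine at C6 as placeholder is preferred to carrying the stilbene, which would not survive the ketene cycloaddition used to make the cyclobutenone. Precursor 21 is smaller by the whole styryl arm, and 22 is a commodity styrene. The forward reaction must be E-selective and tolerate one free phenol.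

**21 from 15 and 16 (key disconnection).** Three bonds of ring C are cut: the two bonds from the hydroxyl-bearing carbon to its ring neighbours, and the bond between the ethoxy-bearing carbon and the CH next to the attachment carbon. The neighbouring cut, the C3–aryl bond, would require arylation of a hindered benzylic centre with control of configuration. The chosen cut leaves C3 carrying only a four-carbon enone and builds the arene under neutral thermal conditions with both stereocentres as spectators. Precursor 15 is simpler by one aromatic ring. The forward reaction must deliver both oxygens meta to the attachment carbon without exception.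

**15 from 14 from 13.** The two ring bonds joining the alkyne carbons to a two-carbon ketene unit are cut, then the two C–Cl bonds are put back. This is the established two-step route from a terminal alkyne to a 3-substituted cyclobutenone through dihaloketene cycloaddition and reductive dechlorination. It reduces the problem to alkyne 13, in which C3 carries a simple ethynyl group. The forward steps must not ionise the C2–O1 bond or touch the aryl bromide.

**13 from 11 (through 12).** The terminal alkyne carbon is removed in a one-carbon homologation of the aldehyde derived from ester 11. The ester is the natural handle because it also allows C3 to be equilibrated. The homologation must run without organolithium reagents so that the aryl bromide stays.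

**11 from 10 from 9.** The C2–C3 bond is cut. Closing the O1–C2 bond instead would be a 5-endo conjugate addition, and cutting C3–C3a leads to the ring-contraction route weighed below. C2–C3 formation by carbene C–H insertion creates both stereocentres from an achiral, acyclic diazo ester under catalyst control. The insertion gives the cis ester 10, and equilibration at C3 gives trans 11. The forward reaction must set C2 with high enantioselectivity; C3 then follows thermodynamically.

**9 from 7 (through 8), 7 from 5 and 1, 5 from 3 and 2, 2 from 1.** The diazo group is traced to the ketone of α-ketoester 7. The two aryl C–O bonds are cut as displacements of fluoride activated by the ortho keto group. The aryl–carbonyl bond is cut as acylation of the aryllithium formed between the two fluorines of 3. Oxalate 2 carries the same benzyl group as alcohol 1, so that ester exchange during the first fluoride displacement cannot release a competing alkoxide. The final methoxide treatment then installs the methyl ether and the methyl ester together. The four building blocks 1, 3, 16 and 22 are all commercial.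

## Roads not taken

**Alternative 1:** Both aryl–C(sp3) bonds, C2–ring B and C3–ring C, would be made in one operation on a benzofuran.
- Forward key step: benzofuran A2 is lithiated at C2 and combined with boronic ester A3 to a boron ate complex. An arylpalladium species from triflate A4, bearing a chiral ferrocenyl bisphosphine, attacks C3 while ring B migrates from boron to C2 on the opposite face. This dearomatises the furan and gives boronate A1 with the aryl groups trans.
- Merits: all three aryl units are joined and both stereocentres set in a single catalytic step, so the route to the protected skeleton would be about half as long as the chosen one.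
- Weak points for this target: C3 is peri to the C4 methoxy group, so the arylpalladium attack is hindered. The migrating aryl is ortho-substituted. The arylpalladium species could instead add across the stilbene already present. Enantio-induction on benzofuran ate complexes is thinly documented compared with vinyl boronates. The tertiary, α-oxygenated benzylic boronate A1 must still be protodeboronated with retention, and the same exhaustive dealkylation remains.
- Comparison: this road is clearly better in convergence and step count. The chosen plan sets against it reaction classes that each have close precedent on this ring system, a stereocentre-forming step proven for 2-aryl-3-carboxylate dihydrobenzofurans, and no bond formation at C3 with an intact, bulky aryl group.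

**Alternative 2:** The C3–C3a bond would be formed by migration of ring A in an oxidative ring contraction of flavanone A5.
- Forward key step: a hypervalent iodine oxidant in strongly acidic orthoester medium attacks the enol ether of A5 at its C3; ring A shifts from the ketal carbon, the ring contracts, and the former carbonyl carbon becomes a methyl ester. The product A6 is the same compound as ester 11 of the chosen route.
- Merits: the flavanone comes from a chalcone in very few steps from cheap materials; no diazo compound or rhodium is needed; the trans relationship follows from the C2 centre already present. It would replace steps 1 to 6 by a sequence probably one or two steps shorter.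
- Weak points for this target: ring B is a 2,4-dimethoxyphenyl group. This makes the flavanone prone to racemise at C2 through reversible ring opening to the chalcone in the acidic medium. It favours migration of ring B (isoflavone formation) over ring A, and it exposes a very electron-rich arene to an electrophilic oxidant. The 5-methoxy group next to the carbonyl adds hindrance.
- Comparison: where it works it is cheaper and shorter to the same intermediate, and everything after 11 would be identical. The chosen plan sets against it a neutral, catalyst-controlled creation of C2 that never puts the C2–O1 bond under acid, and no competition between two migrating aryl groups.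

**Alternative 3:** The C2–C3 and O1–C2 bonds would be formed together in a [4+1] annulation.
- Forward key step: carbonate base eliminates sulfinate from sulfone A7 to give the ring A ortho-quinone methide already carrying ring C and the styryl arm, and deprotonates chiral sulfonium salt A8 (the enantiomer that leads to the 2S,3S product) to its benzylic ylide. The ylide carbon adds to the methide carbon, and the phenoxide displaces the sulfide to close the dihydrofuran, giving hexamethyl ether A9.
- Merits: the complete protected skeleton appears in one step with inherent trans selectivity, and the whole route would be about five steps shorter than the chosen one.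
- Weak points for this target: the methide carbon is flanked by the C4 methoxy group and ring C. The 2,4-dimethoxybenzyl sulfonium salt A8 is itself prone to ionise and is a weak carbon acid. Asymmetric induction with semi-stabilised benzylic ylides and a stoichiometric chiral sulfide is far less secure than with ester-stabilised ylides, because betaine formation is reversible. Regioselective assembly of A7 is a problem of its own.
- Comparison: this road is better in brevity and in building ring C from an ordinary arene. The chosen plan sets against it absolute stereocontrol from a catalytic step with direct precedent, and the fact that the fragile 2,4-dimethoxybenzylic position is never made a leaving-group carbon.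

Key step: step 10

## Route

Assumption: the sense of induction known for dirhodium phthaloyl-tert-leucinate catalysts with 2-(benzyloxy)phenyl diazoacetates (S-configured ligand giving the 2R series) is taken to hold for diazo ester 9; Rh2(R-PTTL)4 is therefore specified, and its enantiomer would be used if the sense proved opposite.

Step 1
Reactants: 1 2,4-dimethoxybenzyl alcohol
Product: 2 bis(2,4-dimethoxybenzyl) oxalate
Conditions: (COCl)2 (0.5 equiv), pyridine, CH2Cl2, −20 → 0 °C
Reagents that add atoms: oxalyl chloride, O=C(Cl)C(=O)Cl
Why: Esterification of a primary benzylic alcohol with a diacid chloride and pyridine; adding the acid chloride to excess alcohol and base at low temperature keeps the intermediate chlorooxalate from collapsing to the benzylic chloride. The benzyl oxalate is made so that the alkoxide exchanged in step 3 is the same one that is to be placed on the ring.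

Step 2
Reactants: 3 1-bromo-3,5-difluorobenzene; 2 bis(2,4-dimethoxybenzyl) oxalate
Product: 5 2,4-dimethoxybenzyl 2-(4-bromo-2,6-difluorophenyl)-2-oxoacetate, via aryllithium 4 (not isolated)
Conditions: LiN(iPr)2 (LDA), THF, −78 °C; then cannulate into 2 (1.3 equiv), THF, −78 °C; aq. NH4Cl at −78 °C
Reagents that add atoms: none
Why: Directed ortho-metalation of 3 occurs at C4, the position flanked by both fluorines; inverse addition of the aryllithium to excess oxalate stops at the tetrahedral adduct, which gives the α-ketoester only on cold quench (acylation of an aryllithium by a dialkyl oxalate).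

Step 3
Reactants: 5 2,4-dimethoxybenzyl 2-(4-bromo-2,6-difluorophenyl)-2-oxoacetate; 1 2,4-dimethoxybenzyl alcohol
Product: 7 methyl 2-{4-bromo-2-[(2,4-dimethoxybenzyl)oxy]-6-methoxyphenyl}-2-oxoacetate, via monofluoro ether 6 (not isolated)
Conditions: NaH, 1 (1.05 equiv), THF, −20 → 0 °C; then NaOMe, MeOH, 50 °C
Reagents that add atoms: sodium methoxide, C[O-].[Na+]
Why: Two successive nucleophilic aromatic substitutions of fluoride ortho to the keto group through Meisenheimer adducts; the first alkoxy group deactivates the ring so one equivalent of the alkoxide of 1 should stop at 6, and ester exchange at that stage is degenerate because the ester carries the same benzyl group. Methoxide in methanol then replaces the second fluoride and transesterifies to the methyl ester; fluoride is displaced far faster than the para bromide.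

Step 4
Reactants: 7 methyl 2-{4-bromo-2-[(2,4-dimethoxybenzyl)oxy]-6-methoxyphenyl}-2-oxoacetate
Product: 9 methyl 2-{4-bromo-2-[(2,4-dimethoxybenzyl)oxy]-6-methoxyphenyl}-2-diazoacetate, via tosylhydrazone 8 (not isolated)
Conditions: TsNHNH2, MeOH, 60 °C; then DBU, CH2Cl2, 0 °C → rt
Reagents that add atoms: p-toluenesulfonyl hydrazide, NNS(=O)(=O)c1ccc(C)cc1
Why: Condensation of the α-ketoester with tosylhydrazide and base-induced loss of sulfinate (Bamford–Stevens diazo synthesis) is the standard entry to aryldiazoacetates; the keto group stays electrophilic despite two ortho substituents because twisting removes its conjugation with the arene.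

Step 5
Reactants: 9 methyl 2-{4-bromo-2-[(2,4-dimethoxybenzyl)oxy]-6-methoxyphenyl}-2-diazoacetate
Product: 10 methyl (2S,3R)-6-bromo-2-(2,4-dimethoxyphenyl)-4-methoxy-2,3-dihydro-1-benzofuran-3-carboxylate (cis)
Conditions: Rh2(R-PTTL)4 (1 mol %), toluene, −78 → −40 °C
Reagents that add atoms: none
Why: Intramolecular 1,5 C–H insertion of the rhodium aryl(methoxycarbonyl)carbene into the benzylic O–CH2 bond, which is activated by the ether oxygen and the electron-rich aryl group; the concerted insertion gives the cis-2-aryl-3-carboxylate, and the chiral carboxylate ligands select one enantiotopic benzylic hydrogen, fixing C2 as S with C3 following as R. The primary C–H bonds of the methoxy group on the other ortho position are much less reactive.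

Step 6
Reactants: 10 methyl (2S,3R)-6-bromo-2-(2,4-dimethoxyphenyl)-4-methoxy-2,3-dihydro-1-benzofuran-3-carboxylate
Product: 11 methyl (2S,3S)-6-bromo-2-(2,4-dimethoxyphenyl)-4-methoxy-2,3-dihydro-1-benzofuran-3-carboxylate (trans)
Conditions: NaOMe (0.5 equiv), MeOH/THF, rt
Reagents that add atoms: none
Why: Base-mediated epimerisation of the ester α-centre to the thermodynamically preferred trans isomer under control of the fixed C2 centre; C2 is not endangered because expulsion of the O1 phenoxide from the enolate would be the reverse of a 5-endo-trig closure, with the C2–O1 bond close to the nodal plane of the enolate.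

Step 7
Reactants: 11 methyl (2S,3S)-6-bromo-2-(2,4-dimethoxyphenyl)-4-methoxy-2,3-dihydro-1-benzofuran-3-carboxylate
Product: 13 (2S,3S)-6-bromo-2-(2,4-dimethoxyphenyl)-3-ethynyl-4-methoxy-2,3-dihydro-1-benzofuran, via aldehyde 12 (not isolated)
Conditions: iBu2AlH (DIBAL-H, 1.2 equiv), CH2Cl2, −78 °C; then MeOH, K2CO3, dimethyl (1-diazo-2-oxopropyl)phosphonate, −78 °C → rt
Reagents that add atoms: dimethyl (1-diazo-2-oxopropyl)phosphonate, CC(=O)C(=[N+]=[N-])P(=O)(OC)OC
Why: Partial reduction of the ester to the aluminium hemiacetal, stable at −78 °C, then release of the aldehyde by methanol in the presence of the Ohira–Bestmann reagent (Seyferth–Gilbert homologation) is a known one-pot ester-to-alkyne protocol; it avoids alkyllithium reagents, so the aryl bromide stays, and any epimerisation of 12 under K2CO3 returns the trans isomer.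

Step 8
Reactants: 13 (2S,3S)-6-bromo-2-(2,4-dimethoxyphenyl)-3-ethynyl-4-methoxy-2,3-dihydro-1-benzofuran
Product: 14 3-[(2S,3R)-6-bromo-2-(2,4-dimethoxyphenyl)-4-methoxy-2,3-dihydro-1-benzofuran-3-yl]-4,4-dichlorocyclobut-2-en-1-one
Conditions: Cl3CCOCl, Zn–Cu couple, Et2O/DME, rt
Reagents that add atoms: trichloroacetyl chloride, ClC(Cl)(Cl)C(Cl)=O
Why: [2+2] cycloaddition of dichloroketene, generated by zinc dehalogenation, with a terminal alkyne; the ketene carbonyl carbon bonds to the unsubstituted alkyne carbon to give the 3-substituted 4,4-dichlorocyclobutenone, and DME ties up the zinc chloride. No stereocentre is touched; the C3 descriptor reads R only because the CCl2 group changes the CIP ranking.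

Step 9
Reactants: 14 3-[(2S,3R)-6-bromo-2-(2,4-dimethoxyphenyl)-4-methoxy-2,3-dihydro-1-benzofuran-3-yl]-4,4-dichlorocyclobut-2-en-1-one
Product: 15 3-[(2S,3S)-6-bromo-2-(2,4-dimethoxyphenyl)-4-methoxy-2,3-dihydro-1-benzofuran-3-yl]cyclobut-2-en-1-one
Conditions: Zn dust, AcOH, TMEDA, EtOH, 0 °C → rt
Reagents that add atoms: none
Why: Reductive dechlorination of the α,α-dichloroketone by zinc in amine-buffered acetic acid is the established route from dichlorocyclobutenones to cyclobutenones; the buffer suppresses conjugate reduction and acid-induced damage, and aryl bromides are inert to zinc dust under these conditions.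

Step 10
Reactants: 15 3-[(2S,3S)-6-bromo-2-(2,4-dimethoxyphenyl)-4-methoxy-2,3-dihydro-1-benzofuran-3-yl]cyclobut-2-en-1-one; 16 ethoxyacetylene
Product: 21 3-[(2S,3S)-6-bromo-2-(2,4-dimethoxyphenyl)-4-methoxy-2,3-dihydro-1-benzofuran-3-yl]-5-ethoxyphenol, via vinylketene 17 (not isolated), via vinylcyclobutenone 18 (not isolated), via dienylketene 19 (not isolated), via cyclohexadienone 20 (not isolated)
Conditions: 16 (3 equiv), toluene, 80 °C, sealed tube
Reagents that add atoms: none
Why: Danheiser benzannulation: thermal 4π electrocyclic opening of 15 gives vinylketene 17, whose carbonyl carbon is attacked by the nucleophilic CH terminus of 16 in a regiospecific [2+2] cycloaddition to give 18. Cyclobutenone 18 opens reversibly (4π) to dienylketene 19, and the isomer with ketene and vinyl termini cis closes by 6π electrocyclisation to 20, which tautomerises to phenol 21. The six-membered carbocycle is thus closed by the 6π electrocyclisation (former carbonyl carbon to former CH2 of the cyclobutenone), its other two new bonds coming from the [2+2] step. No stereocentre is created, since the sp3 carbon of 18 is erased on opening, and C2 and C3 are spectators because the cascade is neutral, uncatalysed and involves no bond to either centre. The selectivity needed is regiochemical: the polarity match between ketene and ynol ether places hydroxyl and ethoxy on the two carbons meta to the attachment carbon and allows no other isomer. Excess 16 is used so that capture of 17 outruns ketene dimerisation and acylation of the product phenol; the aryl bromide and the methoxyarenes do not react with ketenes at this temperature. The closest known reactions are the unions of 3-alkylcyclobutenones with alkoxyacetylenes to give 5-alkylresorcinol monoethers.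

Step 11
Reactants: 21 3-[(2S,3S)-6-bromo-2-(2,4-dimethoxyphenyl)-4-methoxy-2,3-dihydro-1-benzofuran-3-yl]-5-ethoxyphenol; 22 4-methoxystyrene
Product: 23 3-{(2S,3S)-2-(2,4-dimethoxyphenyl)-4-methoxy-6-[(E)-2-(4-methoxyphenyl)ethenyl]-2,3-dihydro-1-benzofuran-3-yl}-5-ethoxyphenol
Conditions: Pd(OAc)2 (5 mol %), P(o-tol)3, Et3N, DMF, 100 °C
Reagents that add atoms: none
Why: Heck reaction: oxidative addition of zerovalent palladium to the aryl bromide, syn insertion of the styrene at its terminal carbon and syn β-hydride elimination give the E-stilbene; the free phenol and both sp3 centres are inert to triethylamine at this temperature.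

Step 12
Reactants: 23 3-{(2S,3S)-2-(2,4-dimethoxyphenyl)-4-methoxy-6-[(E)-2-(4-methoxyphenyl)ethenyl]-2,3-dihydro-1-benzofuran-3-yl}-5-ethoxyphenol
Product: 24 4-{(2S,3S)-3-(3,5-dihydroxyphenyl)-4-hydroxy-6-[(E)-2-(4-hydroxyphenyl)ethenyl]-2,3-dihydro-1-benzofuran-2-yl}benzene-1,3-diol
Conditions: BBr3 (excess), CH2Cl2, −78 → 0 °C; then MeOH, aq. NaHCO3
Reagents that add atoms: none
Why: Lewis-acid cleavage of aryl alkyl ethers by BBr3 (bromide attack on the O-alkyl carbon of the borane adduct) removes the five methyl groups and the ethyl group, and hydrolysis of the aryl borates on quench gives the hexaphenol. The temperature is kept low because the C2–O1 bond is itself a benzylic ether; C3 is not affected by ionisation at C2, so re-closure should return the trans isomer.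

## Compound list

1 | 2,4-dimethoxybenzyl alcohol | COc1ccc(CO)c(OC)c1 | starting material
2 | bis(2,4-dimethoxybenzyl) oxalate | COc1ccc(COC(=O)C(=O)OCc2ccc(OC)cc2OC)c(OC)c1 | intermediate
3 | 1-bromo-3,5-difluorobenzene | Fc1cc(F)cc(Br)c1 | starting material
4 | (4-bromo-2,6-difluorophenyl)lithium | [Li]c1c(F)cc(Br)cc1F | intermediate (not isolated)
5 | 2,4-dimethoxybenzyl 2-(4-bromo-2,6-difluorophenyl)-2-oxoacetate | COc1ccc(COC(=O)C(=O)c2c(F)cc(Br)cc2F)c(OC)c1 | intermediate
6 | 2,4-dimethoxybenzyl 2-{4-bromo-2-[(2,4-dimethoxybenzyl)oxy]-6-fluorophenyl}-2-oxoacetate | COc1ccc(COC(=O)C(=O)c2c(F)cc(Br)cc2OCc2ccc(OC)cc2OC)c(OC)c1 | intermediate (not isolated)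
7 | methyl 2-{4-bromo-2-[(2,4-dimethoxybenzyl)oxy]-6-methoxyphenyl}-2-oxoacetate | COC(=O)C(=O)c1c(OC)cc(Br)cc1OCc1ccc(OC)cc1OC | intermediate
8 | methyl 2-{4-bromo-2-[(2,4-dimethoxybenzyl)oxy]-6-methoxyphenyl}-2-[2-(4-methylbenzenesulfonyl)hydrazinylidene]acetate | COC(=O)C(=NNS(=O)(=O)c1ccc(C)cc1)c1c(OC)cc(Br)cc1OCc1ccc(OC)cc1OC | intermediate (not isolated)
9 | methyl 2-{4-bromo-2-[(2,4-dimethoxybenzyl)oxy]-6-methoxyphenyl}-2-diazoacetate | COC(=O)C(=[N+]=[N-])c1c(OC)cc(Br)cc1OCc1ccc(OC)cc1OC | intermediate
10 | methyl (2S,3R)-6-bromo-2-(2,4-dimethoxyphenyl)-4-methoxy-2,3-dihydro-1-benzofuran-3-carboxylate (cis) | Brc1cc(OC)c2c(c1)O[C@H](c1ccc(OC)cc1OC)[C@@H]2C(=O)OC | intermediate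
11 | methyl (2S,3S)-6-bromo-2-(2,4-dimethoxyphenyl)-4-methoxy-2,3-dihydro-1-benzofuran-3-carboxylate (trans) | Brc1cc(OC)c2c(c1)O[C@H](c1ccc(OC)cc1OC)[C@H]2C(=O)OC | intermediate
12 | (2S,3S)-6-bromo-2-(2,4-dimethoxyphenyl)-4-methoxy-2,3-dihydro-1-benzofuran-3-carbaldehyde | Brc1cc(OC)c2c(c1)O[C@H](c1ccc(OC)cc1OC)[C@H]2C=O | intermediate (not isolated)
13 | (2S,3S)-6-bromo-2-(2,4-dimethoxyphenyl)-3-ethynyl-4-methoxy-2,3-dihydro-1-benzofuran | Brc1cc(OC)c2c(c1)O[C@H](c1ccc(OC)cc1OC)[C@H]2C#C | intermediate
14 | 3-[(2S,3R)-6-bromo-2-(2,4-dimethoxyphenyl)-4-methoxy-2,3-dihydro-1-benzofuran-3-yl]-4,4-dichlorocyclobut-2-en-1-one | Brc1cc(OC)c2c(c1)O[C@H](c1ccc(OC)cc1OC)[C@H]2C1=CC(=O)C1(Cl)Cl | intermediate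
15 | 3-[(2S,3S)-6-bromo-2-(2,4-dimethoxyphenyl)-4-methoxy-2,3-dihydro-1-benzofuran-3-yl]cyclobut-2-en-1-one | Brc1cc(OC)c2c(c1)O[C@H](c1ccc(OC)cc1OC)[C@H]2C1=CC(=O)C1 | intermediate
16 | ethoxyacetylene | C#COCC | starting material
17 | 3-[(2S,3S)-6-bromo-2-(2,4-dimethoxyphenyl)-4-methoxy-2,3-dihydro-1-benzofuran-3-yl]buta-1,3-dien-1-one | Brc1cc(OC)c2c(c1)O[C@H](c1ccc(OC)cc1OC)[C@H]2C(=C)C=C=O | intermediate (not isolated)
18 | 4-{1-[(2S,3S)-6-bromo-2-(2,4-dimethoxyphenyl)-4-methoxy-2,3-dihydro-1-benzofuran-3-yl]ethenyl}-3-ethoxycyclobut-2-en-1-one (ring carbon C4 unassigned) | Brc1cc(OC)c2c(c1)O[C@H](c1ccc(OC)cc1OC)[C@H]2C(=C)C1C(=O)C=C1OCC | intermediate (not isolated)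
19 | (3E)-5-[(2S,3S)-6-bromo-2-(2,4-dimethoxyphenyl)-4-methoxy-2,3-dihydro-1-benzofuran-3-yl]-3-ethoxyhexa-1,3,5-trien-1-one | Brc1cc(OC)c2c(c1)O[C@H](c1ccc(OC)cc1OC)[C@H]2C(=C)/C=C(OCC)\C=C=O | intermediate (not isolated)
20 | 5-[(2S,3S)-6-bromo-2-(2,4-dimethoxyphenyl)-4-methoxy-2,3-dihydro-1-benzofuran-3-yl]-3-ethoxycyclohexa-2,4-dien-1-one | Brc1cc(OC)c2c(c1)O[C@H](c1ccc(OC)cc1OC)[C@H]2C1=CC(OCC)=CC(=O)C1 | intermediate (not isolated)
21 | 3-[(2S,3S)-6-bromo-2-(2,4-dimethoxyphenyl)-4-methoxy-2,3-dihydro-1-benzofuran-3-yl]-5-ethoxyphenol | Brc1cc(OC)c2c(c1)O[C@H](c1ccc(OC)cc1OC)[C@H]2c1cc(O)cc(OCC)c1 | intermediate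
22 | 4-methoxystyrene | C=Cc1ccc(OC)cc1 | starting material
23 | 3-{(2S,3S)-2-(2,4-dimethoxyphenyl)-4-methoxy-6-[(E)-2-(4-methoxyphenyl)ethenyl]-2,3-dihydro-1-benzofuran-3-yl}-5-ethoxyphenol | COc1ccc(/C=C/c2cc(OC)c3c(c2)O[C@H](c2ccc(OC)cc2OC)[C@H]3c2cc(O)cc(OCC)c2)cc1 | intermediate
24 | 4-{(2S,3S)-3-(3,5-dihydroxyphenyl)-4-hydroxy-6-[(E)-2-(4-hydroxyphenyl)ethenyl]-2,3-dihydro-1-benzofuran-2-yl}benzene-1,3-diol | Oc1ccc(/C=C/c2cc(O)c3c(c2)O[C@H](c2ccc(O)cc2O)[C@H]3c2cc(O)cc(O)c2)cc1 | target

## Step count and least certain steps

Total: 12 steps. Longest linear sequence: 12 steps (from 1 through oxalate 2; 11 steps counted from 3).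

**Step 10 (key step).** The process most likely to fail is slow capture of vinylketene 17. At 80 °C the ynol ether 16 is volatile and can fragment thermally, while 17 can dimerise or acylate the product phenol, so material is diverted before the [2+2] step. Fallback: decouple the cascade. Cyclobutenone 15 is irradiated through Pyrex at room temperature in the presence of 16, so that the photochemical ring opening gives 17 and its capture to vinylcyclobutenone 18 takes place cold. Excess 16 is then removed, and 18 is heated alone in toluene to complete the opening, 6π closure and tautomerisation. This sets out from 15 and returns at 21 and makes no compound outside the list.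

**Step 5.** The second ortho substituent (the methoxy group) twists the carbene out of the arene plane, which may erode facial selectivity at the benzylic C–H bond or allow some insertion into the methoxy group, so the ester may be obtained with insufficient enantiomeric purity. Fallback: classical resolution instead of sole reliance on the catalyst. Scalemic 11 is saponified (LiOH, THF/H2O) to (2S,3S)-6-bromo-2-(2,4-dimethoxyphenyl)-4-methoxy-2,3-dihydro-1-benzofuran-3-carboxylic acid F1. Its 1-phenylethylammonium salt F2 is crystallised to purity (the amine enantiomer to be chosen by screening). The acid is liberated and re-esterified with MeI/K2CO3. This sets out from 11 and returns at 11.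

**Step 3.** The second fluoride displacement is slower than the first because the ring now carries a donor and the ketone is partly masked as its hemiketal in methanol. Prolonged heating could then lead to attack at the para bromide or degradation of the ketoester, and over-substitution by the benzylic alkoxide in the first stage would give the bis-benzyl ether. Fallback: install the benzyl ether by phenol alkylation instead of fluoride displacement.
- Aryllithium from 3 (as in step 2) is acylated with dimethyl oxalate to methyl 2-(4-bromo-2,6-difluorophenyl)-2-oxoacetate F3.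
- Excess NaOMe in refluxing MeOH replaces both fluorides to give methyl 2-(4-bromo-2,6-dimethoxyphenyl)-2-oxoacetate F4.
- BCl3 in CH2Cl2 at −78 → 0 °C removes one methyl group through chelation to the ketone oxygen, giving methyl 2-(4-bromo-2-hydroxy-6-methoxyphenyl)-2-oxoacetate F5.
- Mitsunobu etherification of F5 with 1 (PPh3, DIAD, THF) gives 7.

This sets out from 3 and returns at 7.

**Step 7.** The aluminium hemiacetal may not hold, giving over-reduction to the primary alcohol or leaving ester. Aldehyde 12 may also suffer base-mediated loss at C3 (epimerisation followed by slow side reactions) in methanolic carbonate before homologation. Fallback: separate the redox events and use a base-free homologation. Ester 11 is reduced fully (LiBH4, THF) to [(2S,3R)-6-bromo-2-(2,4-dimethoxyphenyl)-4-methoxy-2,3-dihydro-1-benzofuran-3-yl]methanol F6. F6 is oxidised with Dess–Martin periodinane/NaHCO3 to 12, which is treated at −78 °C with lithiated trimethylsilyldiazomethane (Colvin rearrangement) to give 13. This sets out from 11 and returns at 13.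

**Step 8.** Zinc chloride formed with the ketene may ionise the C2–O1 benzylic ether or polymerise the ketene, and the branched propargylic position may slow the cycloaddition, so conversion stalls. Fallback: a keteniminium [2+2] cycloaddition. N,N-dimethylacetamide is activated with Tf2O and 2,4,6-collidine in 1,2-dichloroethane in the presence of 13. This gives N-{3-[(2S,3S)-6-bromo-2-(2,4-dimethoxyphenyl)-4-methoxy-2,3-dihydro-1-benzofuran-3-yl]cyclobut-2-en-1-ylidene}-N-methylmethanaminium trifluoromethanesulfonate F7, and aqueous NaHCO3 hydrolysis gives 15 directly. This sets out from 13 and returns at 15, bypassing 14 and step 9.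

**Step 12.** Lewis-acid ionisation of the C2–O1 bond (a 2,4-dialkoxybenzylic ether) can lead to ring opening, elimination towards a triarylethene or epimerisation, and hydrogen bromide can add to or oligomerise the electron-rich stilbene during the long exposure needed for six dealkylations. Fallback: dealkylate before the stilbene exists and carry the phenols as acetates.
- Bromide 21 is treated with BBr3 (CH2Cl2, −78 → 0 °C) to give 4-[(2S,3S)-6-bromo-3-(3,5-dihydroxyphenyl)-4-hydroxy-2,3-dihydro-1-benzofuran-2-yl]benzene-1,3-diol F8.
- Ac2O/pyridine gives its pentaacetate F9, which can be purified by chromatography and freed of any C2 epimer.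
- Heck coupling of F9 with 4-acetoxystyrene (Pd(OAc)2, P(o-tol)3, Et3N, DMF) gives the hexaacetate of 24, F10.
- Mild methanolysis (K2CO3, MeOH, 0 °C) releases 24.

This sets out from 21 and returns at 24.

## Further compounds

F0 | step 10 | none | none
F1 | step 5 | (2S,3S)-6-bromo-2-(2,4-dimethoxyphenyl)-4-methoxy-2,3-dihydro-1-benzofuran-3-carboxylic acid | Brc1cc(OC)c2c(c1)O[C@H](c1ccc(OC)cc1OC)[C@H]2C(=O)O
F2 | step 5 | 1-phenylethylammonium (2S,3S)-6-bromo-2-(2,4-dimethoxyphenyl)-4-methoxy-2,3-dihydro-1-benzofuran-3-carboxylate (hand of the enantiopure amine not drawn) | Brc1cc(OC)c2c(c1)O[C@H](c1ccc(OC)cc1OC)[C@H]2C(=O)[O-].CC([NH3+])c1ccccc1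
F3 | step 3 | methyl 2-(4-bromo-2,6-difluorophenyl)-2-oxoacetate | COC(=O)C(=O)c1c(F)cc(Br)cc1F
F4 | step 3 | methyl 2-(4-bromo-2,6-dimethoxyphenyl)-2-oxoacetate | COC(=O)C(=O)c1c(OC)cc(Br)cc1OC
F5 | step 3 | methyl 2-(4-bromo-2-hydroxy-6-methoxyphenyl)-2-oxoacetate | COC(=O)C(=O)c1c(O)cc(Br)cc1OC
F6 | step 7 | [(2S,3R)-6-bromo-2-(2,4-dimethoxyphenyl)-4-methoxy-2,3-dihydro-1-benzofuran-3-yl]methanol | Brc1cc(OC)c2c(c1)O[C@H](c1ccc(OC)cc1OC)[C@H]2CO
F7 | step 8 | N-{3-[(2S,3S)-6-bromo-2-(2,4-dimethoxyphenyl)-4-methoxy-2,3-dihydro-1-benzofuran-3-yl]cyclobut-2-en-1-ylidene}-N-methylmethanaminium trifluoromethanesulfonate | Brc1cc(OC)c2c(c1)O[C@H](c1ccc(OC)cc1OC)[C@H]2C1=CC(=[N+](C)C)C1.[O-]S(=O)(=O)C(F)(F)F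
F8 | step 12 | 4-[(2S,3S)-6-bromo-3-(3,5-dihydroxyphenyl)-4-hydroxy-2,3-dihydro-1-benzofuran-2-yl]benzene-1,3-diol | Brc1cc(O)c2c(c1)O[C@H](c1ccc(O)cc1O)[C@H]2c1cc(O)cc(O)c1
F9 | step 12 | pentaacetate of F8: 4-[(2S,3S)-4-acetoxy-6-bromo-3-(3,5-diacetoxyphenyl)-2,3-dihydro-1-benzofuran-2-yl]-1,3-phenylene diacetate | Brc1cc(OC(C)=O)c2c(c1)O[C@H](c1ccc(OC(C)=O)cc1OC(C)=O)[C@H]2c1cc(OC(C)=O)cc(OC(C)=O)c1
F10 | step 12 | hexaacetate of 24 | CC(=O)Oc1ccc(/C=C/c2cc(OC(C)=O)c3c(c2)O[C@H](c2ccc(OC(C)=O)cc2OC(C)=O)[C@H]3c2cc(OC(C)=O)cc(OC(C)=O)c2)cc1
A1 | alternative 1 | 2-{(2S,3S)-2-(2,4-dimethoxyphenyl)-3-(3,5-dimethoxyphenyl)-4-methoxy-6-[(E)-2-(4-methoxyphenyl)ethenyl]-2,3-dihydro-1-benzofuran-2-yl}-4,4,5,5-tetramethyl-1,3,2-dioxaborolane | COc1ccc(/C=C/c2cc(OC)c3c(c2)O[C@](B2OC(C)(C)C(C)(C)O2)(c2ccc(OC)cc2OC)[C@H]3c2cc(OC)cc(OC)c2)cc1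
A2 | alternative 1 | 4-methoxy-6-[(E)-2-(4-methoxyphenyl)ethenyl]-1-benzofuran | COc1ccc(/C=C/c2cc(OC)c3ccoc3c2)cc1
A3 | alternative 1 | 2-(2,4-dimethoxyphenyl)-4,4,5,5-tetramethyl-1,3,2-dioxaborolane | COc1ccc(B2OC(C)(C)C(C)(C)O2)c(OC)c1
A4 | alternative 1 | 3,5-dimethoxyphenyl trifluoromethanesulfonate | COc1cc(OC)cc(OS(=O)(=O)C(F)(F)F)c1
A5 | alternative 2 | (2S)-7-bromo-2-(2,4-dimethoxyphenyl)-5-methoxy-2,3-dihydro-4H-1-benzopyran-4-one | Brc1cc(OC)c2c(c1)O[C@H](c1ccc(OC)cc1OC)CC2=O
A6 | alternative 2 | methyl (2S,3S)-6-bromo-2-(2,4-dimethoxyphenyl)-4-methoxy-2,3-dihydro-1-benzofuran-3-carboxylate (identical with 11) | Brc1cc(OC)c2c(c1)O[C@H](c1ccc(OC)cc1OC)[C@H]2C(=O)OC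
A7 | alternative 3 | 2-[(3,5-dimethoxyphenyl)(4-methylbenzenesulfonyl)methyl]-3-methoxy-5-[(E)-2-(4-methoxyphenyl)ethenyl]phenol (racemic at the sulfonyl-bearing carbon) | COc1ccc(/C=C/c2cc(O)c(C(c3cc(OC)cc(OC)c3)S(=O)(=O)c3ccc(C)cc3)c(OC)c2)cc1
A8 | alternative 3 | trans-1-(2,4-dimethoxybenzyl)-2,5-dimethylthiolan-1-ium trifluoromethanesulfonate (enantiopure; hand not drawn) | COc1ccc(C[S+]2C(C)CCC2C)c(OC)c1.[O-]S(=O)(=O)C(F)(F)F
A9 | alternative 3 | (2S,3S)-2-(2,4-dimethoxyphenyl)-3-(3,5-dimethoxyphenyl)-4-methoxy-6-[(E)-2-(4-methoxyphenyl)ethenyl]-2,3-dihydro-1-benzofuran | COc1ccc(/C=C/c2cc(OC)c3c(c2)O[C@H](c2ccc(OC)cc2OC)[C@H]3c2cc(OC)cc(OC)c2)cc1
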